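## The problem

Podocarpusflavone A (25) is a 3',8''-linked biflavone. Ring B1 of a 5,7,4'-trihydroxyflavone (unit 1: rings A1, C1, B1; plain and single-primed locants) is bonded through C3' to C8'' of ring A2 of a 5,7-dihydroxy-4'-methoxyflavone (unit 2: rings A2, C2, B2; double- and triple-primed locants). The C3'–C8'' bond is the hard part: C8'' lies between the O7''-bearing carbon and C8a'', and C3' lies next to the C4' hydroxyl. The biaryl is therefore tri-ortho-oxygenated and electron-rich on both sides, the least favorable case for joining two finished arenes. There is no stereocenter. Remark on the chemistry: the biaryl axis carries no descriptor in the target and is assumed to rotate freely, so no axial configuration has to be set. The selectivity problems are positional. Ring A2 carries three oxygens, and ring C2 must close through the oxygen next to C8'' (8-aryl flavone), not through the one para to it (6-aryl isomer). Five phenols must end free while only O4''' stays methylated. The γ-pyrones open in hot alkali, and 5-hydroxyflavones can isomerize from 8- to 6-substituted under hot mineral acid (Wessely–Moser rearrangement), so the phenols are best unmasked last under cold Lewis-acid conditions. The enabling feature is that the phenolic carbon C4' of ring B1 sits between C5' and the aryl-bearing C3', with the pyrone-bearing C1' para to it. Ring B1 can thus be built from carbon monoxide (C4') and an open chain C5'–C6'–C1'–C2'–C3' that carries a carboxyl carbon at its center and ring A2 at its end, so the crowded aryl–aryl bond begins as an ordinary aryl–CH= bond.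

## Retrosynthesis

**25 from 24.** No skeletal bond is cut. The five phenols are carried as four benzyl ethers and one methyl ether in 24. The methyl ether sits on O5'' on purpose. It blocks that oxygen while ring C2 is closed, and it is the one methyl ether that a boron trihalide removes by chelation to the peri carbonyl. A single cold Lewis-acid operation should therefore free all five phenols and leave the unassisted O4''' methyl ether.

**24 from 20 and 22.** Ring C1 is cut at O1–C2 and C2–C3. C2 arrives as the methyl ester carbon of 20, and C3–C4 with ring A1 arrive as acetophenone 22. A chalcone route would need an aldehyde and an oxidation, and an acid chloride would need ester hydrolysis first. The Claisen cut uses the ester exactly as the ring synthesis delivers it. The forward step must let an enolate attack the ester without touching the finished pyrone of unit 2, and 20 has no enolizable ketone left to interfere.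

**20 from 17 and 18.** Ring C2 is cut at O1''–C2'' and C2''–C3''. Acetophenone 17 supplies C3''–C4'' and 4-methoxybenzoyl chloride 18 supplies C2'' with ring B2. In 17 only the hydroxyl next to the aryl-bearing carbon is free, so the closure can only give the 8-aryl flavone. Acylation on carbon of the dianion avoids O-aroylation of a phenol wedged between acetyl and aryl.

**17 from 14 by way of 16 and 15.** The C4''–C4a'' bond is cut (C-acetylation) and the protecting groups are exchanged. After removal of the acetals and the acetate from 14, ring A2 of triol 15 is a 2-aryl phloroglucinol monoether whose two free positions are equivalent by symmetry, so acetylation can give only 16. The new ketone then chelates one neighboring hydroxyl and lets the other two phenols be benzylated selectively to 17. Doing this on the simple biaryl, before either pyrone exists, avoids any competition from ring A1.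

**14 from 10 and 11.** This is the key cut. Ring B1 is opened at C4'–C5' and C3'–C4', which releases C4' as carbon monoxide 11 and leaves dienyl acetate 10. Coupling two arenes at the C3'–C8'' bond would pair an ortho-oxygenated halide with a 2,6-dioxygenated aryl metal that is hindered and prone to protodemetalation. Building ring A2 instead would deliver it one carbon short of the acetophenone. The (5+1) cut forms both new bonds away from the crowded axis and delivers ring B1 with exactly the two functions needed: an oxygen ortho to the axis and a carboxyl para to that oxygen. Precursor 10 is acyclic and has no stereocenter. The forward reaction must insert carbon monoxide at a chain terminus and reach a cisoid triene.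

**10 from 5 and 9.** The C1'–C2' bond is cut between the ester-bearing carbon and the styryl unit. A Suzuki–Miyaura coupling of E-alkenylboronate 5 with α-bromo enoate 9 joins two three-functional pieces of similar size. It fixes the E-styryl geometry and sets the acetoxymethyl group cis to the new vinyl group. The coupling must be faster than ionization of the allylic acetate.

**5 from 1 by way of 4 and 2; 9 from 6 by way of 7; 22 from 21.** The C2'=C3' bond comes from a one-carbon boryl olefination of aldehyde 4. The C3'–C8'' bond itself is made as the aryl–formyl bond of 4 by ortho-lithiation of bis-acetal 2, which comes from 5-methoxyresorcinol 1. Bromo enoate 9 comes from methyl 4-bromocrotonate 6 by acetate displacement to 7 and bromination–dehydrobromination. Ketone 22 comes from 2',4',6'-trihydroxyacetophenone 21 by double benzylation. All three branches start from cheap commercial materials.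

## Roads not taken

**Alternative 1: twofold acyl transfer (Baker–Venkataraman) across two ester bridges.**
- Cut: both C2–C3 bonds, of unit 1 and unit 2, in one operation. Each pyrone C2 arrives as an aryl ester carbonyl.
- Forward step: diester A2 has the ring A2 phenol 4-methoxybenzoylated and the ring B1 carboxyl esterified with the phloroacetophenone hydroxyl. Excess strong amide base would convert it by two intramolecular acyl migrations into bis(1,3-diketone) A1. One acid treatment would then close both pyrones and give 24 of the present route.
- Merits: very convergent; both transfers are intramolecular; no finished flavone is exposed to a free enolate.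
- Weak points: A2 presupposes the complete biaryl with acetyl, carboxyl and differentiated phenols, so the C3'–C8'' bond is left unsolved. The phenol to be aroylated is flanked by acetyl and aryl, so O-acylation is slow. Two different esters must be installed chemoselectively, one on a carboxylic acid that first has to be set free. Two enolates and two aryl esters in one molecule allow intermolecular acyl crossover.
- Comparison: in end-game economy alternative 1 is better, with one base and one acid operation against two of each (steps 11 and 13). The chosen plan sets against this that it needs no ester hydrolysis, acylates the dianion of 17 on carbon, and above all makes ring B1 and the biaryl bond in its key step. The intramolecular acyl transfer is kept as the fallback for step 13.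

**Alternative 2: Danheiser benzannulation builds ring A2 on the biaryl carbon.**
- Cut: ring A2 is taken apart instead of ring B1, at C8''–C8a'' and C6''–C7'', with C4a''–C8a'' opened and reclosed.
- Forward step: 3-ethoxycyclobutenone A5 is heated with aryl siloxyalkyne A4, which carries ring B1 with a benzyl ether and a dioxolane-masked aldehyde. Ring opening of A5 to a vinylketene, [2+2] cycloaddition, 4π opening and 6π closure give A3. In A3 the aryl group sits between a free hydroxyl (future O1'') and a silyl ether (future O7''), with ethoxy para to it (future O5'').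
- Merits: thermal and metal-free. The biaryl bond is also made by ring synthesis, so on that point it equals the chosen plan. The three ring A2 oxygens emerge fully differentiated in one step, which is better than the chosen plan, where symmetry and a selective benzylation (step 10) do that work.
- Weak points: A4 is a sensitive ynol silyl ether that needs an ester-to-ynolate homologation next to an acetal, and A5 is a strained reagent that must be prepared. A3 lacks the C4a'' acyl carbon, which must be introduced beside an acid-labile silyl ether and a dioxolane. O5'' ends as an ethyl ether, which is slower to cleave by chelation than a methyl ether. Unit 1 must be grown from an aldehyde through a chalcone and an oxidative cyclization.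
- Comparison: overall length is similar. The chosen plan offers robust intermediates and a catalytic step using carbon monoxide 11, and its product 14 already carries the oxygen and the carboxyl that ring B1 needs.

**Alternative 3: acylketene annulation of phloroglucinol closes unit 1.**
- Cut: C4–C4a and O1–C2 of ring C1, closed onto unprotected phloroglucinol A8.
- Forward step: β-ketoester A7, which already contains unit 2 and ring B1, is heated with A8 without catalyst. Thermal loss of the ester alcohol gives an aroylketene that acylates A8 on carbon, and cyclodehydration gives A6 with free 5- and 7-hydroxyls.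
- Merits: no protection of ring A1, no regiochemical question because A8 is symmetric, and a lighter final deprotection. In protecting-group economy it is better than the chosen plan: it saves step 12 and two debenzylations.
- Weak points: acylketene generation needs a melt well above 200 °C on the most advanced, benzyl-protected intermediate. Excess A8 is needed, and coumarin formation competes if any acid is present. A7 itself needs a Claisen condensation on an ester such as 20, so no step is saved at that point. The biaryl bond is again left open.
- Comparison: the chosen plan sets a low-temperature Claisen condensation (step 13) against the high-temperature melt, and a key step that solves the biaryl bond. Since A7 could be made from 20, alternative 3 is better seen as a variant of the last annulation than as a competing way to build the skeleton.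

Key step: step 7

## Route

Step 1
Reactants: 1 5-methoxyresorcinol (5-methoxybenzene-1,3-diol)
Product: 2 1-methoxy-3,5-bis(methoxymethoxy)benzene
Conditions: MOMCl (2.5 equiv), i-Pr2NEt (3 equiv), CH2Cl2, 0 °C → rt
Reagents that add atoms: chloromethyl methyl ether, COCCl
Why: Williamson-type O-alkylation of both phenols with a reactive α-chloro ether; the acetals should survive the organolithium, chromium and palladium steps and act as ortho-directing groups in step 2.

Step 2
Reactants: 2 1-methoxy-3,5-bis(methoxymethoxy)benzene
Product: 4 4-methoxy-2,6-bis(methoxymethoxy)benzaldehyde, via aryllithium 3 (not isolated)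
Conditions: n-BuLi (1.1 equiv), TMEDA, THF, 0 °C; DMF, 0 °C → rt; H2O
Reagents that add atoms: N,N-dimethylformamide, CN(C)C=O
Why: Directed ortho-metalation; the position between the two chelating OMOM groups should be lithiated in preference to those next to the weaker methoxy director, and formylation of 3 with DMF is standard.

Step 3
Reactants: 4 4-methoxy-2,6-bis(methoxymethoxy)benzaldehyde
Product: 5 2-{(E)-2-[4-methoxy-2,6-bis(methoxymethoxy)phenyl]ethenyl}-4,4,5,5-tetramethyl-1,3,2-dioxaborolane
Conditions: Cl2CHBpin (2 equiv), CrCl2 (8 equiv), LiI (4 equiv), THF, rt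
Reagents that add atoms: 2-(dichloromethyl)-4,4,5,5-tetramethyl-1,3,2-dioxaborolane, ClC(Cl)B1OC(C)(C)C(C)(C)O1
Why: Boron–Takai olefination; the geminal dichromium reagent formed with divalent chromium adds to the aldehyde and eliminates to the E-alkenylboronate, aromatic aldehydes being the standard substrates and MOM ethers being inert.

Step 4
Reactants: 6 methyl (E)-4-bromobut-2-enoate
Product: 7 methyl (E)-4-acetoxybut-2-enoate
Conditions: KOAc (1.5 equiv), 18-crown-6 (cat.), MeCN, 50 °C
Reagents that add atoms: potassium acetate, CC(=O)[O-].[K+]
Why: SN2 displacement of a primary allylic bromide by acetate.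

Step 5
Reactants: 7 methyl (E)-4-acetoxybut-2-enoate
Product: 9 methyl (Z)-4-acetoxy-2-bromobut-2-enoate, via dibromide 8 (not isolated)
Conditions: Br2 (1.05 equiv), CH2Cl2, 0 °C → rt; NEt3 (1.5 equiv), 0 °C → rt
Reagents that add atoms: bromine, BrBr
Why: Anti addition of bromine and amine-induced dehydrobromination (loss of the acidic α-hydrogen and the β-bromide) is the usual route to α-bromo enoates and should give mainly the Z isomer with CH2OAc trans to the ester; any E isomer is harmless because step 7 equilibrates this double bond.

Step 6
Reactants: 5 2-{(E)-2-[4-methoxy-2,6-bis(methoxymethoxy)phenyl]ethenyl}-4,4,5,5-tetramethyl-1,3,2-dioxaborolane; 9 methyl (Z)-4-acetoxy-2-bromobut-2-enoate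
Product: 10 methyl (2E,3E)-2-(2-acetoxyethylidene)-4-[4-methoxy-2,6-bis(methoxymethoxy)phenyl]but-3-enoate
Conditions: PdCl2(dppf) (5 mol %), K3PO4 (3 equiv), THF/H2O (10:1), rt
Reagents that add atoms: none
Why: Suzuki–Miyaura coupling of an E-alkenylboronate with an α-bromoacrylate, both with retention of geometry; oxidative addition to the activated C–Br bond at room temperature should outrun ionization of the allylic acetate, and the phosphate base should spare the acetate.

Step 7
Reactants: 10 methyl (2E,3E)-2-(2-acetoxyethylidene)-4-[4-methoxy-2,6-bis(methoxymethoxy)phenyl]but-3-enoate; 11 carbon monoxide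
Product: 14 methyl 4-acetoxy-3-[4-methoxy-2,6-bis(methoxymethoxy)phenyl]benzoate, via dienylketene 12 (not isolated), via free phenol 13 (not isolated)
Conditions: PdCl2(PPh3)2 (5 mol %), CO (60 atm), Ac2O (2 equiv), NEt3 (2.5 equiv), benzene, 140 °C, autoclave
Reagents that add atoms: acetic anhydride, CC(=O)OC(C)=O
Why: Palladium-catalysed cyclocarbonylation of a 2,4-pentadienyl acetate, a known route to phenyl acetates (cinnamyl acetates give 1-naphthyl acetates in the same way), applied here to a 5-aryl-3-ester member of the class. Zerovalent palladium, formed in situ from PdCl2(PPh3)2 under CO and amine, ionizes the allylic acetate to a divalent η3-allyl palladium complex; CO inserts at the unsubstituted CH2 terminus to form C4'–C5', and NEt3 removes the activated α-hydrogen to release dienylketene 12 and zerovalent palladium. Ring B1 then closes by a thermal disrotatory 6π-electrocyclization in which the ketene carbon bonds to the aryl-bearing diene terminus (C3'–C4'), and the cyclohexadienone tautomerizes to phenol 13, which Ac2O and NEt3 trap as acetate 14. No stereocenter is created. The step needs CO to bridge the two ends of the five-carbon unit and the middle double bond to be cis: the fully substituted, ester-bearing central carbon is the disfavored insertion site, insertion at either terminus leads to the same arene, and η3–η1–η3 interconversion of the allyl palladium species lets the cisoid geometry be reached whatever the geometry of 10. The dienyl unit has no sp3 β-hydrogen, so β-hydride elimination cannot compete; the 2,6-dioxygenated aryl group stays on the outer E position of the cyclizing triene; the amine buffer should keep the MOM acetals intact; and the ester on the central carbon necessarily ends para to the new oxygen.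

Step 8
Reactants: 14 methyl 4-acetoxy-3-[4-methoxy-2,6-bis(methoxymethoxy)phenyl]benzoate
Product: 15 methyl 3-(2,6-dihydroxy-4-methoxyphenyl)-4-hydroxybenzoate
Conditions: HCl (3 M in MeOH), 50 °C
Reagents that add atoms: none
Why: Acid-catalysed acetal exchange removes both MOM groups as dimethoxymethane and the same medium transesterifies the aryl acetate; methanolysis of the methyl ester is degenerate and the methyl ether is untouched.

Step 9
Reactants: 15 methyl 3-(2,6-dihydroxy-4-methoxyphenyl)-4-hydroxybenzoate
Product: 16 methyl 3-(3-acetyl-2,6-dihydroxy-4-methoxyphenyl)-4-hydroxybenzoate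
Conditions: AcOH, BF3·OEt2, 85 °C; aq NaOAc work-up
Reagents that add atoms: acetic acid, CC(=O)O
Why: Friedel–Crafts C-acetylation of a phloroglucinol monoether; the two free positions of ring A2 are equivalent by symmetry so only one ketone can form, the first acetyl group deactivates the ring toward a second, and the ester-deactivated ring B1 should not react.

Step 10
Reactants: 16 methyl 3-(3-acetyl-2,6-dihydroxy-4-methoxyphenyl)-4-hydroxybenzoate
Product: 17 methyl 3-[3-acetyl-6-(benzyloxy)-2-hydroxy-4-methoxyphenyl]-4-(benzyloxy)benzoate
Conditions: BnBr (2.1 equiv), K2CO3 (2.5 equiv), DMF, rt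
Reagents that add atoms: benzyl bromide, BrCc1ccccc1
Why: Williamson etherification under hydrogen-bond control; the ring B1 phenol and the ring A2 phenol para to the acetyl group are free and acidic, whereas the phenol between acetyl and aryl is chelated to the ketone and hindered, the usual basis for selective 4-O-alkylation of 2,4-dihydroxyacetophenones.

Step 11
Reactants: 17 methyl 3-[3-acetyl-6-(benzyloxy)-2-hydroxy-4-methoxyphenyl]-4-(benzyloxy)benzoate; 18 4-methoxybenzoyl chloride
Product: 20 methyl 4-(benzyloxy)-3-[7-(benzyloxy)-5-methoxy-2-(4-methoxyphenyl)-4-oxo-4H-chromen-8-yl]benzoate, via diketone 19 (not isolated)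
Conditions: LiN(SiMe3)2 (3.2 equiv), THF, −78 → −20 °C; 18 (1.05 equiv), −78 °C → rt; 1 M HCl; crude 19, AcOH, H2SO4 (cat.), 60 °C
Reagents that add atoms: none
Why: C-Aroylation of the lithium phenoxide–enolate dianion of an o-hydroxyacetophenone (a one-flask equivalent of the Baker–Venkataraman sequence) followed by acid cyclodehydration; only the oxygen next to the aryl-bearing carbon is free, so the pyrone can close only to the 8-aryl flavone, and at −78 °C the enolate should react with the acid chloride far faster than with the para-alkoxybenzoate ester.

Step 12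
Reactants: 21 2',4',6'-trihydroxyacetophenone
Product: 22 1-[2,4-bis(benzyloxy)-6-hydroxyphenyl]ethanone
Conditions: BnBr (2.1 equiv), K2CO3 (2.2 equiv), DMF, rt
Reagents that add atoms: benzyl bromide, BrCc1ccccc1
Why: Selective Williamson etherification; after two hydroxyls are benzylated the remaining one is chelated to the ketone and should resist alkylation under these mild conditions.

Step 13
Reactants: 20 methyl 4-(benzyloxy)-3-[7-(benzyloxy)-5-methoxy-2-(4-methoxyphenyl)-4-oxo-4H-chromen-8-yl]benzoate; 22 1-[2,4-bis(benzyloxy)-6-hydroxyphenyl]ethanone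
Product: 24 5,7-bis(benzyloxy)-2-{4-(benzyloxy)-3-[7-(benzyloxy)-5-methoxy-2-(4-methoxyphenyl)-4-oxo-4H-chromen-8-yl]phenyl}-4H-chromen-4-one, via diketone 23 (not isolated)
Conditions: 22 (1.5 equiv), LiN(SiMe3)2 (4.5 equiv), THF, −78 → 0 °C; 20, 0 °C → rt; 1 M HCl; crude 23, AcOH, H2SO4 (cat.), 60 °C
Reagents that add atoms: none
Why: Crossed Claisen condensation of the dianion of an o-hydroxyacetophenone with a non-enolizable methyl benzoate, driven by deprotonation of the product diketone, then cyclodehydration to the pyrone; 20 has no enolizable ketone and its 2-aryl-γ-pyrone is a hindered, poor acceptor, so the ester should be the only electrophile.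

Step 14
Reactants: 24 5,7-bis(benzyloxy)-2-{4-(benzyloxy)-3-[7-(benzyloxy)-5-methoxy-2-(4-methoxyphenyl)-4-oxo-4H-chromen-8-yl]phenyl}-4H-chromen-4-one
Product: 25 podocarpusflavone A, 8-[5-(5,7-dihydroxy-4-oxo-4H-chromen-2-yl)-2-hydroxyphenyl]-5,7-dihydroxy-2-(4-methoxyphenyl)-4H-chromen-4-one
Conditions: BCl3 (12 equiv), C6HMe5 (12 equiv), CH2Cl2, −78 °C → rt; MeOH, then H2O
Reagents that add atoms: none
Why: BCl3 with pentamethylbenzene as benzyl-cation scavenger cleaves aryl benzyl ethers at low temperature, and on warming BCl3 cleaves the methyl ether peri to the pyrone carbonyl through a six-membered boron chelate; the unchelated 4'''-methyl ether lacks this assistance and should survive, and no hot protic acid is present that could trigger ring-opening isomerization.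

## Compound list

1 | 5-methoxyresorcinol (5-methoxybenzene-1,3-diol) | COc1cc(O)cc(O)c1 | starting material
2 | 1-methoxy-3,5-bis(methoxymethoxy)benzene | COCOc1cc(OC)cc(OCOC)c1 | intermediate
3 | [4-methoxy-2,6-bis(methoxymethoxy)phenyl]lithium | [Li]c1c(OCOC)cc(OC)cc1OCOC | intermediate
4 | 4-methoxy-2,6-bis(methoxymethoxy)benzaldehyde | COCOc1cc(OC)cc(OCOC)c1C=O | intermediate
5 | 2-{(E)-2-[4-methoxy-2,6-bis(methoxymethoxy)phenyl]ethenyl}-4,4,5,5-tetramethyl-1,3,2-dioxaborolane | COCOc1cc(OC)cc(OCOC)c1/C=C/B1OC(C)(C)C(C)(C)O1 | intermediate
6 | methyl (E)-4-bromobut-2-enoate | COC(=O)/C=C/CBr | starting material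
7 | methyl (E)-4-acetoxybut-2-enoate | COC(=O)/C=C/COC(C)=O | intermediate
8 | methyl (2R*,3S*)-4-acetoxy-2,3-dibromobutanoate (racemic, one enantiomer drawn) | COC(=O)[C@H](Br)[C@H](Br)COC(C)=O | intermediate
9 | methyl (Z)-4-acetoxy-2-bromobut-2-enoate | COC(=O)/C(Br)=C/COC(C)=O | intermediate
10 | methyl (2E,3E)-2-(2-acetoxyethylidene)-4-[4-methoxy-2,6-bis(methoxymethoxy)phenyl]but-3-enoate | CC(=O)OC/C=C(\C=C\c1c(OCOC)cc(OC)cc1OCOC)C(=O)OC | intermediate
11 | carbon monoxide | [C-]#[O+] | starting material
12 | methyl (2E,3E)-4-[4-methoxy-2,6-bis(methoxymethoxy)phenyl]-2-(3-oxoprop-2-en-1-ylidene)but-3-enoate (dienylketene) | O=C=C/C=C(\C=C\c1c(OCOC)cc(OC)cc1OCOC)C(=O)OC | intermediate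
13 | methyl 4-hydroxy-3-[4-methoxy-2,6-bis(methoxymethoxy)phenyl]benzoate | COC(=O)c1ccc(O)c(c1)-c1c(OCOC)cc(OC)cc1OCOC | intermediate
14 | methyl 4-acetoxy-3-[4-methoxy-2,6-bis(methoxymethoxy)phenyl]benzoate | COC(=O)c1ccc(OC(C)=O)c(c1)-c1c(OCOC)cc(OC)cc1OCOC | intermediate
15 | methyl 3-(2,6-dihydroxy-4-methoxyphenyl)-4-hydroxybenzoate | COC(=O)c1ccc(O)c(c1)-c1c(O)cc(OC)cc1O | intermediate
16 | methyl 3-(3-acetyl-2,6-dihydroxy-4-methoxyphenyl)-4-hydroxybenzoate | COC(=O)c1ccc(O)c(c1)-c1c(O)cc(OC)c(C(C)=O)c1O | intermediate
17 | methyl 3-[3-acetyl-6-(benzyloxy)-2-hydroxy-4-methoxyphenyl]-4-(benzyloxy)benzoate | COC(=O)c1ccc(OCc2ccccc2)c(c1)-c1c(OCc2ccccc2)cc(OC)c(C(C)=O)c1O | intermediate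
18 | 4-methoxybenzoyl chloride | COc1ccc(cc1)C(Cl)=O | starting material
19 | methyl 4-(benzyloxy)-3-{6-(benzyloxy)-2-hydroxy-4-methoxy-3-[3-(4-methoxyphenyl)-3-oxopropanoyl]phenyl}benzoate | COC(=O)c1ccc(OCc2ccccc2)c(c1)-c1c(OCc2ccccc2)cc(OC)c(C(=O)CC(=O)c2ccc(OC)cc2)c1O | intermediate
20 | methyl 4-(benzyloxy)-3-[7-(benzyloxy)-5-methoxy-2-(4-methoxyphenyl)-4-oxo-4H-chromen-8-yl]benzoate | COc1ccc(cc1)-c1cc(=O)c2c(OC)cc(OCc3ccccc3)c(c2o1)-c1cc(ccc1OCc1ccccc1)C(=O)OC | intermediate
21 | 2',4',6'-trihydroxyacetophenone | CC(=O)c1c(O)cc(O)cc1O | starting material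
22 | 1-[2,4-bis(benzyloxy)-6-hydroxyphenyl]ethanone | CC(=O)c1c(O)cc(OCc2ccccc2)cc1OCc1ccccc1 | intermediate
23 | 1-[2,4-bis(benzyloxy)-6-hydroxyphenyl]-3-{4-(benzyloxy)-3-[7-(benzyloxy)-5-methoxy-2-(4-methoxyphenyl)-4-oxo-4H-chromen-8-yl]phenyl}propane-1,3-dione | COc1ccc(cc1)-c1cc(=O)c2c(OC)cc(OCc3ccccc3)c(c2o1)-c1cc(ccc1OCc1ccccc1)C(=O)CC(=O)c1c(O)cc(OCc2ccccc2)cc1OCc1ccccc1 | intermediate
24 | 5,7-bis(benzyloxy)-2-{4-(benzyloxy)-3-[7-(benzyloxy)-5-methoxy-2-(4-methoxyphenyl)-4-oxo-4H-chromen-8-yl]phenyl}-4H-chromen-4-one | COc1ccc(cc1)-c1cc(=O)c2c(OC)cc(OCc3ccccc3)c(c2o1)-c1cc(ccc1OCc1ccccc1)-c1cc(=O)c2c(OCc3ccccc3)cc(OCc3ccccc3)cc2o1 | intermediate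
25 | podocarpusflavone A | COc1ccc(-c2cc(=O)c3c(O)cc(O)c(-c4cc(-c5cc(=O)c6c(O)cc(O)cc6o5)ccc4O)c3o2)cc1 | target

## Step count and risk

Total step count: 14. Longest linear sequence: 11 steps (steps 1, 2, 3, 6, 7, 8, 9, 10, 11, 13 and 14 from 1). Steps 4–5 and step 12 are side branches.

**Step 7 (key step).** Substrate 10 is a donor–acceptor diene held at 140 °C. The most likely failure is consumption of 10 before the ketene forms. This could happen by thermal oligomerization, by acetate return with allylic transposition if CO insertion into the ester-substituted allyl unit is slow, or by loss of MOM groups in hot acetic anhydride. The fallback gives up the ring synthesis for a biaryl coupling. It sets out from 2: lithiation as in step 2 and trapping of 3 with 2-isopropoxy-4,4,5,5-tetramethyl-1,3,2-dioxaborolane would give 2-[4-methoxy-2,6-bis(methoxymethoxy)phenyl]-4,4,5,5-tetramethyl-1,3,2-dioxaborolane F1. Suzuki–Miyaura coupling of F1 with commercial methyl 3-bromo-4-hydroxybenzoate F2 (Pd(OAc)2, SPhos, K3PO4, toluene/H2O, 80 °C) would give phenol 13. The conditions of step 8 then convert 13 into 15, where the route is rejoined.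

**Step 6.** Zerovalent palladium may ionize the allylic acetate of 9 or of product 10 in competition with oxidative addition, leading to allyl transfer to the boronate or acetate scrambling. The aqueous base may also hydrolyze the acetate. The fallback installs the leaving group after the coupling. It sets out from 9: acid methanolysis (HCl, MeOH, rt) would give methyl (Z)-2-bromo-4-hydroxybut-2-enoate F3, whose allylic alcohol is not ionized. Coupling of F3 with 5 under the catalyst of step 6 would give methyl (2E,3E)-2-(2-hydroxyethylidene)-4-[4-methoxy-2,6-bis(methoxymethoxy)phenyl]but-3-enoate F4. Acetylation (Ac2O, pyridine, DMAP) returns to the route at 10.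

**Step 9.** Hot Lewis acid on a triol could cause O-acetylation, a second C-acetylation, or acid-promoted loss of water between the ortho,ortho' hydroxyls of the two rings (dibenzofuran formation). The fallback changes the electrophile from an acylium to a nitrilium species (Houben–Hoesch reaction). It sets out from 15: MeCN, ZnCl2 and HCl gas in Et2O at 0 °C would give the ketiminium chloride methyl 3-[2,6-dihydroxy-3-(1-iminioethyl)-4-methoxyphenyl]-4-hydroxybenzoate chloride F5. Brief hydrolysis in warm water returns to the route at 16.

**Step 13.** The ester of 20 is deactivated by the para benzyloxy group and the substrate is bulky, so the Claisen condensation may be slow. Conjugate attack of the enolate or amide on the unit 2 pyrone, with ring opening, could then compete. The fallback makes the acyl transfer intramolecular. It sets out from 20: saponification (LiOH, THF/H2O, rt) would give 4-(benzyloxy)-3-[7-(benzyloxy)-5-methoxy-2-(4-methoxyphenyl)-4-oxo-4H-chromen-8-yl]benzoic acid F6. Esterification with 22 (EDC·HCl, DMAP, CH2Cl2) would give 2-acetyl-3,5-bis(benzyloxy)phenyl 4-(benzyloxy)-3-[7-(benzyloxy)-5-methoxy-2-(4-methoxyphenyl)-4-oxo-4H-chromen-8-yl]benzoate F7. Baker–Venkataraman rearrangement of F7 (KOt-Bu, THF) gives diketone 23, and the acid cyclization of step 13 returns to the route at 24.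

**Step 14.** Once the benzyl ethers are cleaved the polyborate may precipitate and stall cleavage of the chelated O5'' methyl ether. Forcing the reaction could then start to cleave the O4''' methyl ether. The fallback separates the two deprotections. It sets out from 24: hydrogenolysis (H2, Pd/C, THF/MeOH) would give 8-[5-(5,7-dihydroxy-4-oxo-4H-chromen-2-yl)-2-hydroxyphenyl]-7-hydroxy-5-methoxy-2-(4-methoxyphenyl)-4H-chromen-4-one F8. Chelation-controlled demethylation of F8 with AlCl3 in MeCN then gives 25.

## Further compounds

F1 | step 7 | 2-[4-methoxy-2,6-bis(methoxymethoxy)phenyl]-4,4,5,5-tetramethyl-1,3,2-dioxaborolane | COCOc1cc(OC)cc(OCOC)c1B1OC(C)(C)C(C)(C)O1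
F2 | step 7 | methyl 3-bromo-4-hydroxybenzoate | COC(=O)c1ccc(O)c(Br)c1
F3 | step 6 | methyl (Z)-2-bromo-4-hydroxybut-2-enoate | COC(=O)/C(Br)=C/CO
F4 | step 6 | methyl (2E,3E)-2-(2-hydroxyethylidene)-4-[4-methoxy-2,6-bis(methoxymethoxy)phenyl]but-3-enoate | OC/C=C(\C=C\c1c(OCOC)cc(OC)cc1OCOC)C(=O)OC
F5 | step 9 | methyl 3-[2,6-dihydroxy-3-(1-iminioethyl)-4-methoxyphenyl]-4-hydroxybenzoate chloride | COC(=O)c1ccc(O)c(c1)-c1c(O)cc(OC)c(C(C)=[NH2+])c1O.[Cl-]
F6 | step 13 | 4-(benzyloxy)-3-[7-(benzyloxy)-5-methoxy-2-(4-methoxyphenyl)-4-oxo-4H-chromen-8-yl]benzoic acid | COc1ccc(cc1)-c1cc(=O)c2c(OC)cc(OCc3ccccc3)c(c2o1)-c1cc(ccc1OCc1ccccc1)C(=O)O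
F7 | step 13 | 2-acetyl-3,5-bis(benzyloxy)phenyl 4-(benzyloxy)-3-[7-(benzyloxy)-5-methoxy-2-(4-methoxyphenyl)-4-oxo-4H-chromen-8-yl]benzoate | COc1ccc(cc1)-c1cc(=O)c2c(OC)cc(OCc3ccccc3)c(c2o1)-c1cc(ccc1OCc1ccccc1)C(=O)Oc1cc(OCc2ccccc2)cc(OCc2ccccc2)c1C(C)=O
F8 | step 14 | 8-[5-(5,7-dihydroxy-4-oxo-4H-chromen-2-yl)-2-hydroxyphenyl]-7-hydroxy-5-methoxy-2-(4-methoxyphenyl)-4H-chromen-4-one | COc1ccc(cc1)-c1cc(=O)c2c(OC)cc(O)c(c2o1)-c1cc(ccc1O)-c1cc(=O)c2c(O)cc(O)cc2o1
A1 | alternative 1 | 1-[2,4-bis(benzyloxy)-6-hydroxyphenyl]-3-{4-(benzyloxy)-3-[6-(benzyloxy)-2-hydroxy-4-methoxy-3-[3-(4-methoxyphenyl)-3-oxopropanoyl]phenyl]phenyl}propane-1,3-dione | O=C(CC(=O)c1ccc(OCc2ccccc2)c(c1)-c1c(OCc2ccccc2)cc(OC)c(C(=O)CC(=O)c2ccc(OC)cc2)c1O)c1c(O)cc(OCc2ccccc2)cc1OCc1ccccc1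
A2 | alternative 1 | 2-acetyl-3,5-bis(benzyloxy)phenyl 3-[3-acetyl-6-(benzyloxy)-4-methoxy-2-(4-methoxybenzoyloxy)phenyl]-4-(benzyloxy)benzoate | CC(=O)c1c(OC)cc(OCc2ccccc2)c(c1OC(=O)c1ccc(OC)cc1)-c1cc(ccc1OCc1ccccc1)C(=O)Oc1cc(OCc2ccccc2)cc(OCc2ccccc2)c1C(C)=O
A3 | alternative 2 | 2-[2-(benzyloxy)-5-(1,3-dioxolan-2-yl)phenyl]-5-ethoxy-3-(triisopropylsilyloxy)phenol | CCOc1cc(O)c(-c2cc(C3OCCO3)ccc2OCc2ccccc2)c(O[Si](C(C)C)(C(C)C)C(C)C)c1
A4 | alternative 2 | {[2-(benzyloxy)-5-(1,3-dioxolan-2-yl)phenyl]ethynyloxy}triisopropylsilane | CC(C)[Si](OC#Cc1cc(C2OCCO2)ccc1OCc1ccccc1)(C(C)C)C(C)C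
A5 | alternative 2 | 3-ethoxycyclobut-2-en-1-one | CCOC1=CC(=O)C1
A6 | alternative 3 | 7-(benzyloxy)-8-[2-(benzyloxy)-5-(5,7-dihydroxy-4-oxo-4H-chromen-2-yl)phenyl]-5-methoxy-2-(4-methoxyphenyl)-4H-chromen-4-one | COc1ccc(cc1)-c1cc(=O)c2c(OC)cc(OCc3ccccc3)c(c2o1)-c1cc(ccc1OCc1ccccc1)-c1cc(=O)c2c(O)cc(O)cc2o1
A7 | alternative 3 | ethyl 3-{4-(benzyloxy)-3-[7-(benzyloxy)-5-methoxy-2-(4-methoxyphenyl)-4-oxo-4H-chromen-8-yl]phenyl}-3-oxopropanoate | COc1ccc(cc1)-c1cc(=O)c2c(OC)cc(OCc3ccccc3)c(c2o1)-c1cc(ccc1OCc1ccccc1)C(=O)CC(=O)OCC
A8 | alternative 3 | phloroglucinol (benzene-1,3,5-triol) | Oc1cc(O)cc(O)c1
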